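**Retrosynthetic overview**
- Last bond, C3–CH2CO2H: a dioxolan-3-ylium ion (from a 3-ethoxy-1,2-dioxolane) is trapped by a ketene bis(silyl) acetal, which gives the acid directly.
- The only ring, the 1,2-dioxolane, is closed one step before the end: an enol ether carrying a C5 tert-butyl peroxide cyclises through its oxocarbenium ion with loss of isobutene.
- Key C3–C4 bond: an α-peroxy aldehyde is joined to a 1-ethoxyethylidene phosphorane (acetyl anion equivalent), so two carbonyl-level carbons are linked and the aldehyde oxygen is excised.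
- C5–O bond: invertive opening of an (S)-2,2-disubstituted epoxide by t-BuOOH; the epoxide comes from catalytic asymmetric methylene transfer to a methyl ketone.
- Methyl ketone with the side-chain stereocentre: (R)-citronellal, MeMgBr/oxidation, then cross-metathesis/hydrogenation with 6-phenylhex-1-ene.

Assumptions: the La/Li binaphthoxide catalyst made from (S)-BINOL is taken to give the (S)-epoxide from the methyl ketone (if the facial sense proves opposite, the (R)-BINOL catalyst is used); ketene bis(trimethylsilyl) acetal is bought (otherwise it is made in one operation from Me3SiOAc, LiN(iPr)2 and Me3SiCl).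

**Step 1**
Reactants: 1 (R)-citronellal [(3R)-3,7-dimethyloct-6-enal]
Product: 2 (4R)-4,8-dimethylnon-7-en-2-ol (mixture of C2 epimers)
Conditions: MeMgBr, Et2O, 0 °C; aq NH4Cl
Reagents that add atoms: methylmagnesium bromide, C[Mg]Br
Why: Grignard addition to an aldehyde; the citronellal stereocentre (the future side-chain C2') lies β to the carbonyl and is untouched, and the new carbinol centre is an irrelevant mixture because it is oxidised away in step 2.

**Step 2**
Reactants: 2 (4R)-4,8-dimethylnon-7-en-2-ol
Product: 3 (R)-4,8-dimethylnon-7-en-2-one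
Conditions: IBX, EtOAc, 80 °C
Reagents that add atoms: none
Why: Hypervalent-iodine (IBX) oxidation of a secondary alcohol to the methyl ketone, which tolerates the trisubstituted alkene and cannot epimerise the β-methyl stereocentre.

**Step 3**
Reactants: 3 (R)-4,8-dimethylnon-7-en-2-one; 4 6-phenylhex-1-ene
Product: 6 (R)-4-methyl-12-phenyldodecan-2-one, via dodec-7-en-2-one 5 (not isolated)
Conditions: 4 (3 equiv), second-generation Grubbs catalyst RuCl2(=CHPh)(H2IMes)(PCy3) (5 mol %), ClCH2CH2Cl, 45 °C; then H2 (7 bar), 70 °C, same flask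
Reagents that add atoms: none
Why: Olefin cross-metathesis of the prenyl-type trisubstituted alkene with a terminal alkene (driven by loss of volatile isobutene) followed by tandem hydrogenation, the ruthenium alkylidene being converted by H2 into a hydride that saturates the new alkene of 5 without reducing the ketone or the arene and without touching the stereocentre.

**Step 4**
Reactants: 6 (R)-4-methyl-12-phenyldodecan-2-one
Product: 7 (2S)-2-methyl-2-[(2R)-2-methyl-10-phenyldecyl]oxirane
Conditions: Me3S(O)I, NaH, LaLi3[(S)-binaphthoxide]3 (5 mol %), [2,4,6-(MeO)3C6H2]3P=O (5 mol %), 5 Å MS, THF, rt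
Reagents that add atoms: trimethylsulfoxonium iodide, C[S+](C)(C)=O.[I-]
Why: Catalytic asymmetric Corey–Chaykovsky epoxidation of a methyl ketone, in which the chiral La/Li binaphthoxide binds both ketone and sulfoxonium ylide and delivers CH2 to one carbonyl face (catalyst control, about 95:5 expected), setting the quaternary carbon that becomes ring C5 as (S) so that the invertive step 5 gives the required configuration; the minor C5 epimer is a diastereomer and is removed chromatographically at the dioxolane stage.

**Step 5**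
Reactants: 7 (2S)-2-methyl-2-[(2R)-2-methyl-10-phenyldecyl]oxirane
Product: 8 (2R,4R)-2-(tert-butylperoxy)-2,4-dimethyl-12-phenyldodecan-1-ol
Conditions: t-BuOOH (5.5 M in decane, 5 equiv), H3PMo12O40 (2 mol %), Et2O, 0 °C → rt
Reagents that add atoms: tert-butyl hydroperoxide, CC(C)(C)OO
Why: Acid-catalysed ring opening of a 2,2-disubstituted epoxide by a hydroperoxide at the tertiary carbon (the heteropolyacid-catalysed reaction type known for H2O2), which proceeds by backside attack on the activated epoxide and therefore inverts the quaternary centre to (R), the ring-C5 configuration of the target, while the tert-butyl group keeps the peroxide masked.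

**Step 6**
Reactants: 8 (2R,4R)-2-(tert-butylperoxy)-2,4-dimethyl-12-phenyldodecan-1-ol
Product: 9 (2R,4R)-2-(tert-butylperoxy)-2,4-dimethyl-12-phenyldodecanal
Conditions: Dess–Martin periodinane, CH2Cl2, 0 °C → rt
Reagents that add atoms: none
Why: Dess–Martin oxidation of a primary alcohol under neutral, metal-free conditions that leave the di-tert-alkyl peroxide intact, giving an aldehyde whose quaternary α-carbon can neither epimerise nor undergo base-induced peroxide fragmentation.

**Step 7**
Reactants: 10 triphenylphosphine hydrobromide; 11 ethyl vinyl ether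
Product: 12 (1-ethoxyethyl)triphenylphosphonium bromide (racemic)
Conditions: CH2Cl2, 0 °C → rt
Reagents that add atoms: none
Why: Markovnikov addition of Ph3P·HBr to an enol ether (protonation to the oxocarbenium ion and capture by the phosphine), the standard route to α-alkoxyalkyl phosphonium salts.

**Step 8 (key step)**
Reactants: 9 (2R,4R)-2-(tert-butylperoxy)-2,4-dimethyl-12-phenyldodecanal; 12 (1-ethoxyethyl)triphenylphosphonium bromide
Product: 13 (4R,6R)-4-(tert-butylperoxy)-2-ethoxy-4,6-dimethyl-14-phenyltetradec-2-ene (E/Z mixture)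
Conditions: 12, NaN(SiMe3)2, THF, −78 °C; then 9, −78 → 0 °C
Reagents that add atoms: none
Why: Wittig olefination with an α-alkoxyalkylidene phosphorane that acts as an acetyl anion equivalent, so that the aldehyde carbon (future C4) is joined to the future ketal carbon C3 and the aldehyde oxygen leaves as Ph3P=O; the aldehyde has no α-hydrogen, hindered dialkyl peroxides survive ylides at low temperature, and no stereocentre is made or touched (the alkene geometry is irrelevant).

**Step 9**
Reactants: 13 (4R,6R)-4-(tert-butylperoxy)-2-ethoxy-4,6-dimethyl-14-phenyltetradec-2-ene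
Product: 14 (3RS,5R)-3-ethoxy-3,5-dimethyl-5-[(2R)-2-methyl-10-phenyldecyl]-1,2-dioxolane
Conditions: TfOH (5 mol %), 4 Å MS, CH2Cl2, −40 → 0 °C
Reagents that add atoms: none
Why: Proposed new method: C-protonation of the enol ether gives an oxocarbenium ion at C3 that is captured in a 5-exo mode by the distal peroxide oxygen, and the resulting trialkylperoxonium ion loses the tert-butyl cation as isobutene to close the 1,2-dioxolane with C5 untouched and C3 formed as an irrelevant ketal epimer mixture; the closest known reaction types are the dealkylative cyclisation of tert-butyl peroxides onto halonium or mercurinium ions and the acid-mediated closure of γ-hydroperoxy ketals to 3-alkoxy-1,2-dioxolanes.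

**Step 10**
Reactants: 14 (3RS,5R)-3-ethoxy-3,5-dimethyl-5-[(2R)-2-methyl-10-phenyldecyl]-1,2-dioxolane
Product: 16 2-[(3R,5R)-3,5-dimethyl-5-[(2R)-2-methyl-10-phenyldecyl]-1,2-dioxolan-3-yl]acetic acid, via silyl ester 15 (not isolated)
Conditions: CH2=C(OSiMe3)2 (2 equiv), Me3SiOTf (0.2 equiv), CH2Cl2, −78 °C; aq NaH2PO4 work-up; chromatography
Reagents that add atoms: ketene bis(trimethylsilyl) acetal, C=C(O[Si](C)(C)C)O[Si](C)(C)C
Why: Lewis acid-mediated substitution of a peroxyketal by a silyl ketene acetal (Mukaiyama-type addition to a peroxycarbenium ion), a known way to 1,2-dioxolane-3-acetates that leaves C5 untouched; C3 is set by attack on the planar dioxolan-3-ylium ion, whose two faces differ only by the remote C5 methyl versus CH2 groups, so roughly equal amounts of the C3 epimers are expected and the (3R) acid (C3 and C5 methyls cis by NOE) is isolated by chromatography after the silyl ester 15 hydrolyses on work-up.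

**Compound list**
1 | (R)-citronellal, (3R)-3,7-dimethyloct-6-enal | C[C@H](CCC=C(C)C)CC=O | starting material
2 | (4R)-4,8-dimethylnon-7-en-2-ol (C2 epimers) | C[C@H](CCC=C(C)C)CC(C)O | intermediate
3 | (R)-4,8-dimethylnon-7-en-2-one | C[C@H](CCC=C(C)C)CC(C)=O | intermediate
4 | 6-phenylhex-1-ene | C=CCCCCc1ccccc1 | starting material
5 | (4R)-4-methyl-12-phenyldodec-7-en-2-one (E/Z, formed in the flask) | C[C@H](CCC=CCCCCc1ccccc1)CC(C)=O | intermediate
6 | (R)-4-methyl-12-phenyldodecan-2-one | C[C@H](CCCCCCCCc1ccccc1)CC(C)=O | intermediate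
7 | (2S)-2-methyl-2-[(2R)-2-methyl-10-phenyldecyl]oxirane | C[C@H](CCCCCCCCc1ccccc1)C[C@@]1(C)CO1 | intermediate
8 | (2R,4R)-2-(tert-butylperoxy)-2,4-dimethyl-12-phenyldodecan-1-ol | C[C@H](CCCCCCCCc1ccccc1)C[C@](C)(CO)OOC(C)(C)C | intermediate
9 | (2R,4R)-2-(tert-butylperoxy)-2,4-dimethyl-12-phenyldodecanal | C[C@H](CCCCCCCCc1ccccc1)C[C@](C)(C=O)OOC(C)(C)C | intermediate
10 | triphenylphosphine hydrobromide | [PH+](c1ccccc1)(c1ccccc1)c1ccccc1.[Br-] | starting material
11 | ethyl vinyl ether | C=COCC | starting material
12 | (1-ethoxyethyl)triphenylphosphonium bromide (racemic) | CCOC(C)[P+](c1ccccc1)(c1ccccc1)c1ccccc1.[Br-] | intermediate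
13 | (4R,6R)-4-(tert-butylperoxy)-2-ethoxy-4,6-dimethyl-14-phenyltetradec-2-ene (E/Z) | C[C@H](CCCCCCCCc1ccccc1)C[C@](C)(C=C(C)OCC)OOC(C)(C)C | intermediate
14 | (3RS,5R)-3-ethoxy-3,5-dimethyl-5-[(2R)-2-methyl-10-phenyldecyl]-1,2-dioxolane | C[C@H](CCCCCCCCc1ccccc1)C[C@]1(C)CC(C)(OCC)OO1 | intermediate
15 | trimethylsilyl 2-[(3R,5R)-3,5-dimethyl-5-[(2R)-2-methyl-10-phenyldecyl]-1,2-dioxolan-3-yl]acetate (formed in the flask) | C[C@H](CCCCCCCCc1ccccc1)C[C@]1(C)C[C@](C)(CC(=O)O[Si](C)(C)C)OO1 | intermediate
16 | 2-[(3R,5R)-3,5-dimethyl-5-[(2R)-2-methyl-10-phenyldecyl]-1,2-dioxolan-3-yl]acetic acid | C[C@H](CCCCCCCCc1ccccc1)C[C@]1(C)C[C@](C)(CC(=O)O)OO1 | target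

**Totals**
Total step count: 10 (including the one-step preparation of 12). Longest linear sequence: 9 steps from 1 (steps 1–6 and 8–10).

**Three steps most likely to fail**

Step 8 (a hindered, disubstituted α-alkoxy ylide must add to a neopentyl-type aldehyde). The fallback sets out from 9 and comes back at 14. The carbonyl-to-carbonyl join is made in two stages with the unhindered, commercial formyl anion equivalent. Aldehyde 9 and Ph3P=CHOMe (from (methoxymethyl)triphenylphosphonium chloride and KN(SiMe3)2, THF, −78 °C) give the methyl enol ether F1. Dilute HCl in wet THF hydrolyses it to the β-peroxy aldehyde F2. MeTi(OiPr)3 (THF, −40 to 0 °C) adds methyl without attacking the peroxide and gives the carbinol F3. Dess–Martin periodinane then gives the β-(tert-butylperoxy) ketone F4, which with EtOH and catalytic TfOH closes to 14 in the manner of step 9.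

Step 9 (new ring closure; the tert-butyl group may not leave, or the allylic peroxide may ionise before C-protonation). The fallback sets out from 7 and comes back at 14. The peroxide is carried as a silyl peroxide, whose acid-mediated closure is the established hydroperoxy-ketal route to 3-alkoxy-1,2-dioxolanes. Epoxide 7 with anhydrous ethereal H2O2 and catalytic H3PMo12O40 gives, with the same inversion, the hydroperoxy alcohol F5. Et3SiCl/imidazole (1 equiv, −40 °C) silylates the more acidic hydroperoxide to give the silyl peroxide F6. Dess–Martin oxidation gives the aldehyde F7, and olefination with the ylide from 12 gives the enol ether F8. Camphorsulfonic acid in wet CH2Cl2 removes the silyl group, and the free hydroperoxide closes onto the oxocarbenium ion to give 14.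

Step 10 (little facial bias at C3, so the acid forms as an epimer mixture that may be hard to separate). The fallback sets out from 14 and comes back at 16. Dioxolane 14 is treated with 1-(tert-butyldimethylsilyloxy)-1-methoxyethene and Me3SiOTf to give the methyl ester F9 together with its C3 epimer F10; the esters should separate more easily than the acids. The unwanted F10 is recycled with Et2NH in CF3CH2OH, which opens it by retro-Michael reaction to the hydroperoxy enoate F11 and re-closes it to an F9/F10 mixture without touching C5. LiOH (THF/H2O, 0 °C) then hydrolyses F9 to 16.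

**Further compounds**
F1 | step 8 | (3R,5R)-3-(tert-butylperoxy)-1-methoxy-3,5-dimethyl-13-phenyltridec-1-ene (E/Z) | C[C@H](CCCCCCCCc1ccccc1)C[C@](C)(C=COC)OOC(C)(C)C
F2 | step 8 | (3R,5R)-3-(tert-butylperoxy)-3,5-dimethyl-13-phenyltridecanal | C[C@H](CCCCCCCCc1ccccc1)C[C@](C)(CC=O)OOC(C)(C)C
F3 | step 8 | (4R,6R)-4-(tert-butylperoxy)-4,6-dimethyl-14-phenyltetradecan-2-ol (C2 epimers) | C[C@H](CCCCCCCCc1ccccc1)C[C@](C)(CC(C)O)OOC(C)(C)C
F4 | step 8 | (4R,6R)-4-(tert-butylperoxy)-4,6-dimethyl-14-phenyltetradecan-2-one | C[C@H](CCCCCCCCc1ccccc1)C[C@](C)(CC(C)=O)OOC(C)(C)C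
F5 | step 9 | (2R,4R)-2-hydroperoxy-2,4-dimethyl-12-phenyldodecan-1-ol | C[C@H](CCCCCCCCc1ccccc1)C[C@](C)(CO)OO
F6 | step 9 | (2R,4R)-2,4-dimethyl-12-phenyl-2-[(triethylsilyl)peroxy]dodecan-1-ol | C[C@H](CCCCCCCCc1ccccc1)C[C@](C)(CO)OO[Si](CC)(CC)CC
F7 | step 9 | (2R,4R)-2,4-dimethyl-12-phenyl-2-[(triethylsilyl)peroxy]dodecanal | C[C@H](CCCCCCCCc1ccccc1)C[C@](C)(C=O)OO[Si](CC)(CC)CC
F8 | step 9 | (4R,6R)-2-ethoxy-4,6-dimethyl-14-phenyl-4-[(triethylsilyl)peroxy]tetradec-2-ene (E/Z) | C[C@H](CCCCCCCCc1ccccc1)C[C@](C)(C=C(C)OCC)OO[Si](CC)(CC)CC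
F9 | step 10 | methyl 2-[(3R,5R)-3,5-dimethyl-5-[(2R)-2-methyl-10-phenyldecyl]-1,2-dioxolan-3-yl]acetate | C[C@H](CCCCCCCCc1ccccc1)C[C@]1(C)C[C@](C)(CC(=O)OC)OO1
F10 | step 10 | methyl 2-[(3S,5R)-3,5-dimethyl-5-[(2R)-2-methyl-10-phenyldecyl]-1,2-dioxolan-3-yl]acetate | C[C@H](CCCCCCCCc1ccccc1)C[C@]1(C)C[C@@](C)(CC(=O)OC)OO1
F11 | step 10 | methyl (5R,7R)-5-hydroperoxy-3,5,7-trimethyl-15-phenylpentadec-2-enoate (E/Z) | C[C@H](CCCCCCCCc1ccccc1)C[C@](C)(CC(C)=CC(=O)OC)OO
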